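The runs were generated by integration for substances that don't exist; scatter was added.

I chose to judge the oak flask by one time, how long its coupling partner lasts, and I read that time from the earlier runs.

common to all: coupling partner 0.0750 M; free catalyst 0.00150 M

|  | substrate | target | time |
|---|---|---|---|
| maple | 0.0500 M |  |  |
| elm | 0.100 M |  |  |
| cedar | 0.0500 M | 0.0250 M |  |
| oak | 0.230 M |  | 15 min |

| maple run: time / min | maple run: [target] / M | elm run: time / min | elm run: [target] / M | cedar run: time / min | cedar run: [target] / M |
|---|---|---|---|---|---|
| 0.85 | 0.0031 | 0.85 | 0.0059 | 0.85 | 0.0301 |
| 2.6 | 0.0085 | 2.6 | 0.0190 | 2.6 | 0.0383 |
| 4.9 | 0.0168 | 4.9 | 0.0343 | 4.9 | 0.0470 |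
| 7.8 | 0.0242 | 7.8 | 0.0484 | 7.8 | 0.0542 |
| 11 | 0.0303 | 11 | 0.0569 | 11 | 0.0590 |
| 15 | 0.0347 | 15 | 0.0632 | 15 | 0.0636 |

(readings scatter by 5 × 10⁻⁴ M)

- how the opening rate goes with [substrate] round the charge of the maple run: the exponent of the rate at two percent of substrate gone to target (one fixed amount of target, the same in the runs compared)
- target in the oak run at 15 min, as a share of the substrate charged

- Overall: substrate + coupling partner -> target, with free catalyst as catalyst.
- Constant volume, constant temperature.
- The analysis sees a species whether free or bound.
- An order is taken over about fifteen percent of the charge, up and down.

The order came first. At 0.85 min the elm reading stood at 1.90 times the maple reading and at 2.6 min at 2.24 times, and elm holds twice the substrate, so I took the opening rate as first order in substrate. The maple and elm flasks charge the same coupling partner, and I assumed first order there too. The maple reading at 2.6 min, divided by that time and by both charges, then read as a rate constant of 0.872 /M/min.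

In the oak flask the coupling partner is the limiting reagent, since substrate is charged at 0.230 M against 0.0750 M, so its target has a ceiling of 32.6% of the substrate charged. With substrate in excess I treated the decay of the coupling partner in the oak flask as roughly pseudo-first-order. I call the partner life the time for it to fall by a factor e with substrate held at its charge and the rate constant at its opening value, the inverse of their product: 4.99 min for oak. So 15 min is 3.01 lives, which by my reckoning leaves 4.95% of the coupling partner and gives target at 31.0%. The cedar flask, charged with target, read a gain of 1.65 times what the maple flask gained by 0.85 min, while making that much target costs the oak flask 10.9% of its substrate. I judged that in the oak flask the speeding would outweigh the loss, and I committed to a figure between 31.0% and the ceiling.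

The forecast gave an order of 0.97, and 32.3% for the oak flask on the ground that “the partner is essentially exhausted by 15 min”. Its figure lies inside my bracket.

The oak flask gave 32.6% at 15 min, and the order in substrate round the maple charge came to 1.0.

    free catalyst + substrate ⇌ catalyst-substrate complex (49.38 /M/min, 4.866 /min)
    catalyst-substrate complex + coupling partner → target + free catalyst (1374 /M/min)
    free catalyst + target → spent catalyst + target (3.630 /M/min)
    substrate + coupling partner + target → 2 target (29.34 /M²/min)

That figure matches the ceiling of 32.6%, and the conversion of free catalyst into spent catalyst made no difference to it. It stands 1.6 percentage points above what 3.01 lives gave. In the elm flask the partner life is 11.5 min, which puts target at half of the substrate charged after 12.6 min, while the elm run reached it in 8.38 min.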